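A closed, stirred flask at constant volume holds a solid substrate, which has to dissolve before it reacts, with a protic impurity beside it.

in all of them: solid substrate 0.20 M
- Monday's: protic impurity 0.028 M; temperature 105 °C; run made earlier
- Thursday's: protic impurity 0.044 M; temperature 125 °C; run made earlier
- green: protic impurity 0.0200 M; temperature 110 °C; time 8.0 h
- amber: protic impurity 0.0200 M; temperature 140 °C; time 8.0 h
- ochre: protic impurity 0.0200 M; at 140 °C until 6.0 h, from then on at 110 °C; time 8.0 h
- violet: protic impurity 0.0200 M; temperature 125 °C; time 8.0 h

| run | time / h | target / % | solid substrate / % |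
|---|---|---|---|
| Monday's | 0.500 | 0.5 | 82.6 |
| Monday's | 1.33 | 1.3 | 58.7 |
| Monday's | 2.50 | 6.8 | 32.6 |
| Monday's | 4.00 | 19.2 | 0.1 |
| Monday's | 6.00 | 36.8 | 0 |
| Monday's | 8.00 | 47.3 | 0 |
| Monday's | 10.0 | 53.2 | 0.3 |
| Thursday's | 0.417 | 1.4 | 84.9 |
| Thursday's | 0.667 | 3.7 | 75.5 |
| Thursday's | 1.00 | 7.8 | 64.4 |
| Thursday's | 1.33 | 11.2 | 52.6 |
| Thursday's | 2.00 | 19.0 | 29.1 |
| Thursday's | 3.00 | 29.2 | 1.0 |
| Thursday's | 5.00 | 25.0 | 0 |

(readings scatter by 0.5 percentage points)

1. the best flask by amount of target, in percent of the solid substrate charged; "all alike" if 1.5 percentage points covers them all (green / amber / ochre / violet / all alike)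
2. amount of target at the end, in percent of the solid substrate charged, green
3. amount of target at the end, in percent of the solid substrate charged, amber
4. amount of target at the end, in percent of the solid substrate charged, ochre
5. amount of target at the end, in percent of the solid substrate charged, violet

- as a solid, counted per litre of solution: solid substrate
- at the start none of the solid substrate is in solution
- what has only dissolved of solid substrate counts as not reacted
- a reading or a percentage of target counts all its forms, free or not

Two numbers do not go together. Up to the first reading the solid falls by 0.348 h⁻¹ in Monday's run at 105 °C and by 0.362 h⁻¹ in Thursday's at 125 °C, as fractions of the charge. These agree, though I expect a chemical step to feel that gap in temperature.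

I clear this up through the order of the rate. The early loss matches across the two runs, and in Thursday's run it does not slow as the solid shrinks, so I take it as zero order in the solid and take the concentration that sets it to be that of dissolved material, which starts at none. Thursday's solid falls in a straight line from 84.9% to 29.1%, a slope of 0.352 h⁻¹. I call this the feed: the fraction of the charge leaving the solid per hour while the solution stays thin.

Monday's solid later slows to 0.223 h⁻¹, less than the feed, which I read as dissolved material piling up. In Monday's run at 4.00 h the solid reads 0.1% and target 19.2%, so 80.7% of the charge lies in forms I cannot read.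

The feed is a clock: at this slope half the charge leaves the solid in 1.42 h and the whole in 2.84 h. I expect a flask at 140 °C to keep that clock and one at 110 °C to lag it. Over its last two readings Monday's target climbs from 47.3% to 53.2%, while over its last two Thursday's falls from 29.2% to 25.0%, so I put green, at 110 °C beside Monday's 105 °C, first.

The forecast names green best, with 50% for green, 10% for amber, 14% for ochre and 24% for violet, and finds that “the solid is used up at a nearly constant” rate.

The flasks give 53.4% in green, 0.323% in amber, 1.49% in ochre and 16.8% in violet, so green is best.

    intermediate ⇌ isomer of the product (K = 230, k = 0.0707 h⁻¹, Ea = 127 kJ mol⁻¹, ΔH = −28.0 kJ mol⁻¹)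
    solid substrate ⇌ starting material, rate k2*(cs2 - [starting material]) while solid is left; crystals form when [starting material] > cs2 (solubility = 0.140 M, k = 0.568 h⁻¹)
    starting material → intermediate (k = 0.840 h⁻¹, Ea = 116 kJ mol⁻¹)
    starting material + protic impurity → quenched substrate (k = 4.66 L mol⁻¹ h⁻¹, Ea = 72.0 kJ mol⁻¹)
    starting material + target ⇌ idle adduct, settled at all times (K = 12.0 L mol⁻¹, ΔH = −53.0 kJ mol⁻¹)
    intermediate ⇌ target (K = 2.50, k = 0.494 h⁻¹, Ea = 115 kJ mol⁻¹, ΔH = −88.0 kJ mol⁻¹)
    (constants at 110 °C)

At 8.00 h amber holds isomer of the product at 95.5% of the charge, against 13.0% in green. The feed reckons half the charge out of the solid by 1.42 h; ochre, still at 140 °C then, reaches 50 percent conversion at 1.39 h, while green at 110 °C reaches it later, at 2.57 h. In the neighbour, ochre read at 2.0 h, the feed leaves 29.6% as solid, and the solid stands at 23.9%.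

The numbers in the tables were computed for an exercise; the scatter is artificial.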